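**Strategy.** The plan rests on ring E, the seven-membered ring of the primed guaianolide half (C1', C5'–C10'): oxygenated C6' and methylene-bearing C10' are 1,5-related through C7'–C8'–C9', and C7' carries the C11'–C12' lactone arm. This is the pattern left by a de Mayo two-carbon ring expansion. The precursor is the but-3-enoyl enol ester of a cis-bicyclo[3.3.0]octane-1,3-dione that already holds ring D (C3' as ketal). One operation (irradiation, then hydroxide) adds the tethered alkene across C6'=C9', cleaves C6'–C9' and delivers ring E with both ketones and the acetic acid arm. The product is carried to dehydrozaluzanin C, which supplies both halves of the target by a Diels–Alder union.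

Key step: step 5

Remark (numbering): guaiane numbering throughout; primed locants belong to the half whose C4' is the spiro carbon, unprimed locants to the half with the tertiary alcohol at C2.
Remark (precursor design): enol esters of cyclic 1,3-diones are vinylogous anhydrides that exchange acyl groups between the two oxygens and rearrange to the C-acyl trione under nucleophilic catalysis. The absolute configuration of 9 is therefore secured by resolution of the racemate, and the unwanted enantiomer is returned to meso 6 by mild methanolysis (K2CO3, MeOH).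
Remark (structure check): 9 as drawn is 1'R,5'S and 11 is 1'R,5'S,7'S; both map onto H-1'α, H-5'α, H-7'α of the target, so no correction is needed.
Assumption: 1 is used as the cis (meso) diester.

Step 1
Reactants: 1 dimethyl cis-4-oxocyclopentane-1,2-dicarboxylate
Product: 2 dimethyl cis-4,4-(ethylenedioxy)cyclopentane-1,2-dicarboxylate
Conditions: HOCH2CH2OH, TsOH·H2O (cat.), toluene, reflux, Dean–Stark
Reagents that add atoms: ethylene glycol, OCCO
Why: Acid-catalysed ketalisation with azeotropic removal of water should mask the ring-D ketone (future C3') and leave the meso cis-diester untouched.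

Step 2
Reactants: 2 dimethyl cis-4,4-(ethylenedioxy)cyclopentane-1,2-dicarboxylate; 3 tert-butyl acetate
Product: 5 tert-butyl cis-7,7-(ethylenedioxy)-2,4-dioxobicyclo[3.3.0]octane-3-carboxylate, via open-chain β-keto ester 4 (not isolated)
Conditions: LiN(iPr)2 (3.2 equiv), THF, −78 → 50 °C; 1 M HCl to pH 4, 0 °C
Reagents that add atoms: none
Why: A crossed Claisen condensation of the tert-butyl acetate enolate with one ester, then Dieckmann-type closure of the β-keto ester enolate onto the second ester, should give the stabilised tricarbonyl anion, and only the cis-fused bicyclo[3.3.0]octane can close, so the future H-1' and H-5' stay cis.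

Step 3
Reactants: 5 tert-butyl cis-7,7-(ethylenedioxy)-2,4-dioxobicyclo[3.3.0]octane-3-carboxylate
Product: 6 cis-7,7-(ethylenedioxy)bicyclo[3.3.0]octane-2,4-dione
Conditions: TsOH (1 mol %, anhydrous), toluene, 100 °C
Reagents that add atoms: none
Why: Acid-catalysed loss of isobutene from the tert-butyl ester and decarboxylation of the resulting 2-carboxy-1,3-dione should give the meso dione, the ketal surviving because no water is present.

Step 4
Reactants: 6 cis-7,7-(ethylenedioxy)bicyclo[3.3.0]octane-2,4-dione; 7 but-3-enoic acid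
Product: 9 (1'R,5'S)-4-(but-3-enoyloxy)-7,7-(ethylenedioxy)-cis-bicyclo[3.3.0]oct-3-en-2-one, via but-3-enoyl chloride 8 (not isolated)
Conditions: 7, (COCl)2, DMF (cat.), CH2Cl2, 0 → 25 °C; then 6, pyridine, CH2Cl2, −30 °C; preparative SFC on an amylose tris(3,5-dimethylphenylcarbamate) phase, CO2/MeCN
Reagents that add atoms: none
Why: O-acylation of the enolised 1,3-dione by the acid chloride with a weak base and no nucleophilic catalyst should give the racemic enol ester without O-to-C acyl shift or alkene conjugation, and resolution on the chiral phase supplies the enantiomer whose acylated oxygen sits on the future C6' (1'R,5'S).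

Step 5
Reactants: 9 (1'R,5'S)-4-(but-3-enoyloxy)-7,7-(ethylenedioxy)-cis-bicyclo[3.3.0]oct-3-en-2-one
Product: 11 2-[(1'R,5'S,7'S)-3',3'-(ethylenedioxy)-6',10'-dioxo-cis-hydroazulen-7'-yl]acetic acid, via cyclobutane-fused lactone photoadduct 10 (not isolated)
Conditions: hν (350 nm, Pyrex), degassed MeCN (5 mM), −10 °C; then LiOH, THF/H2O, 0 °C, 30 min; 1 M HCl to pH 3, 0 °C
Reagents that add atoms: lithium hydroxide, [Li+].[OH-]
Why: Proposed new method: excitation of the β-acyloxy enone and intersystem crossing should give a triplet that bonds C6' to the internal alkene carbon C7' (5-exo-trig, rule of five, closing the γ-lactone) and then collapses the C9'/C8' 1,4-biradical to the cyclobutane (straight, fused adduct); hydroxide then opens the lactone and the C6' alkoxide cleaves the strained C6'–C9' bond by retro-aldol, so the five- and four-membered rings merge into seven-membered ring E by ring expansion, not by direct closure. The closest known reactions are the de Mayo reaction of 3-acyloxy-2-cycloalkenones with alkenes and intramolecular enone–alkene [2+2] photocycloadditions through three-atom tethers; only the placement of the alkene in the acyl group is untested. The one new stereocentre, C7', is fixed by bonding on the convex face of the cis-bicyclo[3.3.0]octenone (syn to H-5') and by the cis lactone–cyclobutane fusion that the tether enforces, which leaves H-7' cis to H-5' after fragmentation. The step needs straight, not crossed, regiochemistry (secured by the three-atom tether), cycloaddition faster than photo-Fries acyl shift (favoured by the intramolecular alkene), and no epimerisation at C1', C5' or C7' (brief LiOH at 0 °C).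

Step 6
Reactants: 11 2-[(1'R,5'S,7'S)-3',3'-(ethylenedioxy)-6',10'-dioxo-cis-hydroazulen-7'-yl]acetic acid
Product: 12 2-[3',3'-(ethylenedioxy)-10'-methylidene-6'-oxo-cis-hydroazulen-7'-yl]acetic acid
Conditions: Ph3PCH3Br (1.3 equiv), KOtBu (2.3 equiv), THF, 0 → 25 °C; 1 M HCl to pH 3
Reagents that add atoms: methyltriphenylphosphonium bromide, C[P+](c1ccccc1)(c1ccccc1)c1ccccc1.[Br-]
Why: Wittig methylenation should occur at the C10' ketone (one branched α-carbon) and not at the C6' ketone (two branched α-carbons and a neighbouring carboxylate), and the short, cold reaction is meant to keep C1' from epimerising.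

Step 7
Reactants: 12 2-[3',3'-(ethylenedioxy)-10'-methylidene-6'-oxo-cis-hydroazulen-7'-yl]acetic acid
Product: 13 2-[10'-methylidene-3',6'-dioxo-cis-hydroazulen-7'-yl]acetic acid
Conditions: 1 M HCl, THF, 25 °C
Reagents that add atoms: water, O
Why: Acid hydrolysis of the dioxolane should unveil the C3' ketone and give the C3'/C6' 1,4-diketone, the 1,1-disubstituted alkene tolerating dilute acid at room temperature.

Step 8
Reactants: 13 2-[10'-methylidene-3',6'-dioxo-cis-hydroazulen-7'-yl]acetic acid
Product: 15 2-[4'-(dimethylaminomethyl)-10'-methylidene-3',6'-dioxo-cis-hydroazulen-7'-yl]acetic acid, via tris(trimethylsilyl) bis-enol ether 14 (not isolated)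
Conditions: TMSOTf (4 equiv), Et3N (6 equiv), CH2Cl2, 0 → 25 °C; then Me2N=CH2+ I− (1.05 equiv), 0 °C; aq. NaHCO3, then pH 6 buffer
Reagents that add atoms: Eschenmoser's salt (N,N-dimethylmethyleneiminium iodide), C[N+](C)=C.[I-]
Why: In this Mukaiyama–Mannich reaction, equilibrating silylation of the 1,4-diketone should give the conjugated bis(silyloxy)diene C3'=C4'–C5'=C6', so that C4' and not C2' is the nucleophilic ring-D carbon, the iminium ion attacks secondary C4' in preference to fully substituted C5', and hydrolytic protonation of C5' on the convex face (syn to H-1') restores the cis ring fusion; the uncontrolled C4' centre is erased in step 11.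

Step 9
Reactants: 15 2-[4'-(dimethylaminomethyl)-10'-methylidene-3',6'-dioxo-cis-hydroazulen-7'-yl]acetic acid
Product: 17 4'-(dimethylaminomethyl)-3'-hydroxyguai-10'(14')-en-12',6'α-olide lacking C13', via dihydroxy amino acid 16 (not isolated)
Conditions: Li, NH3(l), THF, t-BuOH, −78 °C; NH4Cl; then 2 M HCl (pH 2), 25 °C; NaHCO3 to pH 9
Reagents that add atoms: none
Why: Dissolving-metal reduction of both ketones under thermodynamic control should place the C6' oxygen pseudo-equatorial (α, trans to the C5'–C4' and C7'–C11' bonds), and acidification closes the trans-fused γ-lactone onto the C12' acid; the C3' carbinol centre is erased in step 12.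

Step 10
Reactants: 17 4'-(dimethylaminomethyl)-3'-hydroxyguai-10'(14')-en-12',6'α-olide lacking C13'
Product: 18 4',11'-bis(dimethylaminomethyl)-3'-hydroxyguai-10'(14')-en-12',6'α-olide
Conditions: LiN(iPr)2 (2.5 equiv), THF, −78 °C; Me2N=CH2+ I−, −78 → 0 °C; aq. NH4Cl
Reagents that add atoms: Eschenmoser's salt (N,N-dimethylmethyleneiminium iodide), C[N+](C)=C.[I-]
Why: Mannich reaction of the lactone enolate (the alcohol being held as its lithium alkoxide) should install C13' at C11', whose configuration is irrelevant because it becomes trigonal in step 11.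

Step 11
Reactants: 18 4',11'-bis(dimethylaminomethyl)-3'-hydroxyguai-10'(14')-en-12',6'α-olide
Product: 20 3'-hydroxyguaia-4'(15'),10'(14'),11'(13')-trien-12',6'α-olide, via bis(N-oxide) 19 (not isolated)
Conditions: mCPBA (2.05 equiv), CH2Cl2, −78 → 0 °C; basic Al2O3 filtration; then DMSO–THF, 65 °C
Reagents that add atoms: none
Why: Amine oxidation is far faster than epoxidation of the 1,1-disubstituted alkene, and the double Cope elimination (syn, five-membered transition state) can only take the β-hydrogens on C4' and C11', so both exocyclic methylenes should form.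

Step 12
Reactants: 20 3'-hydroxyguaia-4'(15'),10'(14'),11'(13')-trien-12',6'α-olide
Product: 21 dehydrozaluzanin C
Conditions: Dess–Martin periodinane, NaHCO3, CH2Cl2, 0 → 25 °C
Reagents that add atoms: none
Why: Dess–Martin oxidation of the allylic C3' alcohol should converge both epimers on the exocyclic enone without moving the alkenes.

Step 13
Reactants: 21 dehydrozaluzanin C
Product: 24 2-hydroxydehydrozaluzanin C, via trimethylsilyl dienol ether 22 (not isolated), via 2-(trimethylsilyloxy) ketone 23 (not isolated)
Conditions: TMSOTf, Et3N, CH2Cl2, −78 °C; pentane, filter; then mCPBA, NaHCO3, CH2Cl2, −40 °C; then citric acid, MeOH, 0 °C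
Reagents that add atoms: mCPBA (3-chloroperoxybenzoic acid), OOC(=O)c1cccc(Cl)c1
Why: In this Rubottom oxidation the C3 ketone can enolise only toward C2 and the electron-rich silyl enol ether should be epoxidised before the other alkenes; the C2 configuration does not matter because C2 is oxidised in step 14.

Step 14
Reactants: 24 2-hydroxydehydrozaluzanin C
Product: 25 2-hydroxy-3-oxoguaia-1,4(15),10(14),11(13)-tetraen-12,6α-olide
Conditions: Dess–Martin periodinane, CH2Cl2, 0 °C
Reagents that add atoms: none
Why: Dess–Martin oxidation of the α-ketol should give the cyclopentane-1,2-dione, which exists as the enol toward C1 (diosphenol) because that enol is conjugated with C10=C14 and the C3 ketone.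

Step 15
Reactants: 25 2-hydroxy-3-oxoguaia-1,4(15),10(14),11(13)-tetraen-12,6α-olide; 21 dehydrozaluzanin C (3 equiv)
Product: 28 target dimer CNP0269880.2, via trimethylsilyl enol ether 26 (not isolated), via silylated cycloadduct 27 (not isolated)
Conditions: BSA (1.2 equiv), toluene, 25 °C; then 21, BHT, 50 °C; then HF·pyridine, THF, 0 °C
Reagents that add atoms: none
Why: Diels–Alder reaction of the 1-silyloxy diene C14=C10–C1=C2(OSiMe3) with the exocyclic enone C4'=C15' of 21 in the ortho sense (C14–C15' and C2–C4'), through the endo transition state (C3' carbonyl over the diene), on the convex α-face of the dienophile (syn to H-5') and on the diene face anti to axial H-5, should set C2 (S) and spiro C4' (R); fluoride then frees the tertiary alcohol without base, so retro-aldol cleavage is avoided.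

**Compound list**

1 | dimethyl cis-4-oxocyclopentane-1,2-dicarboxylate (meso) | COC(=O)[C@H]1CC(=O)C[C@H]1C(=O)OC | starting material
2 | dimethyl cis-4,4-(ethylenedioxy)cyclopentane-1,2-dicarboxylate (meso) | COC(=O)[C@H]1CC2(OCCO2)C[C@H]1C(=O)OC | intermediate
3 | tert-butyl acetate | CC(=O)OC(C)(C)C | starting material
4 | methyl cis-2-(3-tert-butoxy-3-oxopropanoyl)-4,4-(ethylenedioxy)cyclopentane-1-carboxylate (racemic, one enantiomer drawn) | COC(=O)[C@H]1CC2(OCCO2)C[C@H]1C(=O)CC(=O)OC(C)(C)C | intermediate
5 | tert-butyl cis-7,7-(ethylenedioxy)-2,4-dioxobicyclo[3.3.0]octane-3-carboxylate (meso, enolised) | CC(C)(C)OC(=O)C1C(=O)[C@@H]2CC3(OCCO3)C[C@@H]2C1=O | intermediate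
6 | cis-7,7-(ethylenedioxy)bicyclo[3.3.0]octane-2,4-dione (meso, enolised; carbonyls are C6'/C10', C3 is C9', ring fusion C1'/C5', ketal C3') | O=C1CC(=O)[C@@H]2CC3(OCCO3)C[C@H]12 | intermediate
7 | but-3-enoic acid | C=CCC(=O)O | starting material
8 | but-3-enoyl chloride | C=CCC(=O)Cl | intermediate
9 | (1'R,5'S)-4-(but-3-enoyloxy)-7,7-(ethylenedioxy)-cis-bicyclo[3.3.0]oct-3-en-2-one (enol ester on O–C6', ketone C10') | C=CCC(=O)OC1=CC(=O)[C@@H]2CC3(OCCO3)C[C@H]12 | intermediate
10 | photoadduct: γ-lactone (C6'–O–C12'–C11'–C7') cis-fused to cyclobutane C6'–C7'–C8'–C9' on the C10' ketone, new bonds on the face of H-5' | O=C1C[C@@H]2C[C@H]3C(=O)[C@@H]4CC5(OCCO5)C[C@@H]4[C@@]23O1 | intermediate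
11 | 2-[(1'R,5'S,7'S)-3',3'-(ethylenedioxy)-6',10'-dioxo-cis-hydroazulen-7'-yl]acetic acid (H-1', H-5', H-7' all α) | OC(=O)C[C@@H]1CCC(=O)[C@@H]2CC3(OCCO3)C[C@@H]2C1=O | intermediate
12 | 2-[3',3'-(ethylenedioxy)-10'-methylidene-6'-oxo-cis-hydroazulen-7'-yl]acetic acid | OC(=O)C[C@@H]1CCC(=C)[C@@H]2CC3(OCCO3)C[C@@H]2C1=O | intermediate
13 | 2-[10'-methylidene-3',6'-dioxo-cis-hydroazulen-7'-yl]acetic acid | OC(=O)C[C@@H]1CCC(=C)[C@@H]2CC(=O)C[C@@H]2C1=O | intermediate
14 | trimethylsilyl ester of the 3',6'-bis(trimethylsilyloxy)-3',5'-diene | C[Si](C)(C)OC(=O)C[C@@H]1CCC(=C)[C@@H]2CC(O[Si](C)(C)C)=CC2=C1O[Si](C)(C)C | intermediate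
15 | 2-[4'-(dimethylaminomethyl)-10'-methylidene-3',6'-dioxo-cis-hydroazulen-7'-yl]acetic acid (C4' epimers) | OC(=O)C[C@@H]1CCC(=C)[C@@H]2CC(=O)C(CN(C)C)[C@@H]2C1=O | intermediate
16 | 3',6'α-dihydroxy amino acid (C3', C4' epimers) | OC(=O)C[C@@H]1CCC(=C)[C@@H]2CC(O)C(CN(C)C)[C@@H]2[C@H]1O | intermediate
17 | 4'-(dimethylaminomethyl)-3'-hydroxyguai-10'(14')-en-12',6'α-olide lacking C13' (trans-lactone; C3', C4' epimers) | CN(C)CC1C(O)C[C@H]2C(=C)CC[C@H]3CC(=O)O[C@@H]3[C@H]21 | intermediate
18 | 4',11'-bis(dimethylaminomethyl)-3'-hydroxyguai-10'(14')-en-12',6'α-olide (C3', C4', C11' epimers) | CN(C)CC1C(O)C[C@H]2C(=C)CC[C@H]3C(CN(C)C)C(=O)O[C@@H]3[C@H]21 | intermediate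
19 | bis(N-oxide) of 18 | C[N+](C)([O-])CC1C(O)C[C@H]2C(=C)CC[C@H]3C(C[N+](C)(C)[O-])C(=O)O[C@@H]3[C@H]21 | intermediate
20 | 3'-hydroxyguaia-4'(15'),10'(14'),11'(13')-trien-12',6'α-olide (zaluzanin C and its C3 epimer) | C=C1C(O)C[C@H]2C(=C)CC[C@H]3C(=C)C(=O)O[C@@H]3[C@H]21 | intermediate
21 | dehydrozaluzanin C (1R,5R,6S,7S; H-1α, H-5α, H-6β, H-7α) | C=C1C(=O)C[C@H]2C(=C)CC[C@H]3C(=C)C(=O)O[C@@H]3[C@H]21 | intermediate
22 | 3-(trimethylsilyloxy)guaia-2,4(15),10(14),11(13)-tetraen-12,6α-olide | C=C1C(O[Si](C)(C)C)=C[C@H]2C(=C)CC[C@H]3C(=C)C(=O)O[C@@H]3[C@H]21 | intermediate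
23 | 2-(trimethylsilyloxy)dehydrozaluzanin C (C2 epimers) | C=C1C(=O)C(O[Si](C)(C)C)[C@H]2C(=C)CC[C@H]3C(=C)C(=O)O[C@@H]3[C@H]21 | intermediate
24 | 2-hydroxydehydrozaluzanin C (C2 epimers) | C=C1C(=O)C(O)[C@H]2C(=C)CC[C@H]3C(=C)C(=O)O[C@@H]3[C@H]21 | intermediate
25 | 2-hydroxy-3-oxoguaia-1,4(15),10(14),11(13)-tetraen-12,6α-olide (diosphenol) | C=C1C(=O)C(O)=C2C(=C)CC[C@H]3C(=C)C(=O)O[C@@H]3[C@@H]12 | intermediate
26 | trimethylsilyl ether of 25 | C=C1C(=O)C(O[Si](C)(C)C)=C2C(=C)CC[C@H]3C(=C)C(=O)O[C@@H]3[C@@H]12 | intermediate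
27 | 2-O-trimethylsilyl ether of the target | C=C1C(=O)[C@]2(O[Si](C)(C)C)C3=C(CC[C@H]4C(=C)C(=O)O[C@@H]4[C@@H]13)CC[C@]21C(=O)C[C@H]2C(=C)CC[C@H]3C(=C)C(=O)O[C@@H]3[C@H]21 | intermediate
28 | target dimer CNP0269880.2 (2S, 4'R; C2–C4' and C14–C15' bonds) | C=C1C(=O)[C@]2(O)C3=C(CC[C@H]4C(=C)C(=O)O[C@@H]4[C@@H]13)CC[C@]21C(=O)C[C@H]2C(=C)CC[C@H]3C(=C)C(=O)O[C@@H]3[C@H]21 | target

**Step count and risks**

Total step count: 15. Longest linear sequence: 15 steps (1 → 28); 21 enters step 15 a second time as the dienophile.

1. Step 5 (Proposed new method). What may go wrong: a photo-Fries 1,3-acyl shift of the enol ester to the C-acyl trione may outrun cycloaddition, the alkene may add in the crossed sense, or the ring-fusion carbons and C7' may epimerise during the hydroxide stage. Fallback (known chemistry, the classical intermolecular de Mayo reaction): starting from 6, acetylation (Ac2O, pyridine) gives the racemic enol acetate F1. Irradiation (350 nm) of F1 with excess methyl but-3-enoate gives the head-to-tail acetoxycyclobutane F2. NaOMe in MeOH removes the acetate, and the cyclobutanolate fragments to the diketo methyl ester F3, with C7' equilibrated through the C6' enolate. LiOH hydrolysis and resolution of the racemic acid (chiral-phase SFC or crystallisation of the 1-phenylethylammonium salt, using the amine enantiomer that furnishes the 1'R,5'S,7'S acid) rejoin the route at 11.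

2. Step 8. What may go wrong: silylation toward C2' or C7' may give a non-conjugated bis-enol ether that reacts at C2', the iminium ion may attack C5', or C5' may be protonated on the wrong face so that the cis ring fusion is lost. Fallback (ring D is methylenated statistically after the lactone is in place, so C5' is never made trigonal): starting from 12, Li/NH3 as in step 9 and then aqueous HCl give in one operation the 3'-keto trans-lactone F4 (lactonisation and ketal hydrolysis). LiN(iPr)2 (2.2 equiv) and Me2N=CH2+ I− aminomethylate the lactone enolate and the kinetic ketone enolates, giving the 4',11'-bis-Mannich base F5 and its 2',11'-regioisomer F6, which are separated by chromatography. MeI and then NaHCO3 on F5 (double E1cB elimination) give 21.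

3. Step 15. What may go wrong: cycloaddition may be slow because two fully substituted carbons (C2 and C4') must be joined, the diene may dimerise through its own C4=C15 enone, or the dienophile may approach the wrong diene face. Fallback (the C2–C4' bond is made while C2 still carries hydrogen and the oxygen is added afterwards): starting from 21, TBSOTf and Et3N give the silyl dienol ether F7. Pd(OAc)2 in MeCN (Saegusa–Ito oxidation) in the presence of excess 21 generates the cross-conjugated trienone F8, which is trapped in situ as the Diels–Alder adduct F9. Deprotonation of the doubly activated C2–H (KN(SiMe3)2, THF, −78 °C) and α-hydroxylation of the dienolate with 2-(phenylsulfonyl)-3-phenyloxaziridine give 28.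

**Further compounds**

F1 | step 5 | 4-acetoxy-7,7-(ethylenedioxy)-cis-bicyclo[3.3.0]oct-3-en-2-one (racemic, one enantiomer drawn) | CC(=O)OC1=CC(=O)[C@@H]2CC3(OCCO3)C[C@H]12
F2 | step 5 | head-to-tail photoadduct: 6'-acetoxy cyclobutane with the CH2CO2Me arm on C7' (racemic) | COC(=O)C[C@@H]1C[C@H]2C(=O)[C@@H]3CC4(OCCO4)C[C@@H]3[C@@]12OC(C)=O
F3 | step 5 | methyl ester of racemic 11 | COC(=O)C[C@@H]1CCC(=O)[C@@H]2CC3(OCCO3)C[C@@H]2C1=O
F4 | step 8 | 3'-oxoguai-10'(14')-en-12',6'α-olide lacking C13' and C15' | O=C1C[C@H]2C(=C)CC[C@H]3CC(=O)O[C@@H]3[C@H]2C1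
F5 | step 8 | 4',11'-bis(dimethylaminomethyl)-3'-oxoguai-10'(14')-en-12',6'α-olide | CN(C)CC1C(=O)C[C@H]2C(=C)CC[C@H]3C(CN(C)C)C(=O)O[C@@H]3[C@H]21
F6 | step 8 | 2',11'-bis(dimethylaminomethyl) regioisomer of F5 | CN(C)CC1C(=O)C[C@@H]2[C@H]3OC(=O)C(CN(C)C)[C@@H]3CCC(=C)[C@H]12
F7 | step 15 | 3-(tert-butyldimethylsilyloxy)guaia-2,4(15),10(14),11(13)-tetraen-12,6α-olide | C=C1C(O[Si](C)(C)C(C)(C)C)=C[C@H]2C(=C)CC[C@H]3C(=C)C(=O)O[C@@H]3[C@H]21
F8 | step 15 | 3-oxoguaia-1,4(15),10(14),11(13)-tetraen-12,6α-olide (trienone) | C=C1C(=O)C=C2C(=C)CC[C@H]3C(=C)C(=O)O[C@@H]3[C@@H]12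
F9 | step 15 | 2-deoxy analogue of the target (C2–H cycloadduct) | C=C1C(=O)[C@@H]2C3=C(CC[C@H]4C(=C)C(=O)O[C@@H]4[C@@H]13)CC[C@]21C(=O)C[C@H]2C(=C)CC[C@H]3C(=C)C(=O)O[C@@H]3[C@H]21
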